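The target of the north-east run rose in a nearly straight line, and the meeting sat down to read that line before forecasting these flasks.

| setting | north-east | Wednesday's | Saturday's | Thursday's | Tuesday's | Friday's | Monday's |
|---|---|---|---|---|---|---|---|
| starting material | 0.20 M | 0.18 M | 0.18 M | 0.18 M | 0.18 M | 0.50 M | 0.060 M |
| gas | 31 mM (held) | 31 mM (held) | 31 mM (held) | 31 mM (held) | 31 mM (held) | 31 mM (held) | 31 mM (held) |
| free catalyst | 1 mol% | 1 mol% | 1 mol% | 0.5 mol% | 3 mol% | 0.3 mol% | 1 mol% |
| temperature | −20 °C | −20 °C | −40 °C | −35 °C | −20 °C | 10 °C | −40 °C |
| remark | run made earlier |  |  |  |  |  |  |
| time |  | 1.0 h | 1.0 h | 1.0 h | 1.0 h | 1.0 h | 1.0 h |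

- north-east (time / min: target / %, starting material / %): 3.00: 3.4, 96.3; 5.00: 5.2, 95.5; 8.00: 7.7, 89.4; 12.0: 14.5, 83.5; 20.0: 25.1, 76.0; 40.0: 47.6, 52.9

(readings scatter by 1 percentage point)

- at the start none of the gas is in solution
- the earlier runs do not show what temperature does; that part of a forecast is a guess
- no earlier run changes the charge of free catalyst; that part of a forecast is a guess

- the flasks by amount of target, in percent of the starting material charged, highest first, at 1.0 h (Wednesday's / Saturday's / Thursday's / Tuesday's / Friday's / Monday's)
- the amount of target, in percent of the starting material charged of the flask you put first, at 1.0 h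
- the amount of target, in percent of the starting material charged of the flask you put last, at 1.0 h

Two of us attended: the forecaster and I. On the first item we accepted the reading: 47.6% of the charge had become target after 40.0 min, with no clear bend, although the starting material had fallen to 52.9%. The forecaster took this to mean that concentration drops out, and put it this way: “Percent conversion should then depend on mol% and temperature, not concentration.”

I objected that a second thing can draw a straight line. At its saturation the gas in solution equals 15.5% of the north-east charge, and the target had reached 3.07 times that. None of the gas is in solution at the start, so, supposing one gas per target, the gas taken up had to enter during the run, and that entry could be the rate-limiting step.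

I therefore proposed a number to carry. The north-east slope, multiplied by its charge, gives a gas draw of 2.38 mM min⁻¹. For Tuesday's flask, draw times time divided by charge comes to 79.3%. I called this the feed share, the fraction of a flask's charge that this draw turns into target in the asked time. This is a pace read from one run, not a proven limit, but I committed to Tuesday's first at about that figure, even with 3 mol% of catalyst against 1 mol%. The runs show nothing about temperature, so I offered no figure for last place.

The forecast was entered as Tuesday's > Friday's > Wednesday's > Saturday's > Thursday's > Monday's, with 98% at the top and 7% at the bottom.

The flasks gave Tuesday's > Wednesday's > Friday's > Saturday's > Thursday's > Monday's, with 77.3% first and 19.3% last.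

    starting material + reagent + free catalyst → free catalyst + target (k = 71000 L² mol⁻² h⁻¹, Ea = 39.0 kJ mol⁻¹)
    gas ⇌ reagent, rate k2*(csat - [reagent]) (kL = 7.90 h⁻¹)
    2 free catalyst → spent catalyst (k = 310 L mol⁻¹ h⁻¹, Ea = 36.0 kJ mol⁻¹)
    (constants at −20 °C)

Tuesday's flask stands 2 percentage points under its feed share, and at 1.00 h its reagent is at 64.0% of saturation. A neighbouring flask keeps Tuesday's recipe but holds 0.072 M of starting material. The same reckoning gives it a feed share of 198%, which is above its whole charge. At 1.00 h that flask has reached 83.4% target, more than the 77.3% of Tuesday's flask, its reagent stands at 88.2% of saturation, and 17% of its starting material remains.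

All runs were computed with constants of no real substance; scatter was added.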